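Time is what we count in here: each new flask stops at 6.0 min, and we want to know how many half-lives of the electrophile fit into that time.

| flask | electrophile | nucleophile | protic impurity | remark | time |
|---|---|---|---|---|---|
| ash | 0.21 M | 1.4 equiv | 0.021 M | run made earlier |  |
| maple | 0.21 M | 2.5 equiv | 0.021 M | run made earlier |  |
| birch | 0.21 M | 3.4 equiv | 0.021 M | run made earlier |  |
| violet | 0.21 M | 1.80 equiv | 0.0210 M |  | 6.0 min |
| green | 0.21 M | 2.30 equiv | 0.0210 M |  | 6.0 min |
| blue | 0.21 M | 3.00 equiv | 0.0210 M |  | 6.0 min |

| run | time / min | electrophile / % | target / % |
|---|---|---|---|
| ash | 0.250 | 98.9 | 1.2 |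
| ash | 0.500 | 96.9 | 2.2 |
| ash | 1.33 | 92.3 | 6.2 |
| ash | 3.00 | 85.5 | 11.0 |
| maple | 0.833 | 90.8 | 7.4 |
| maple | 1.50 | 86.2 | 10.7 |
| maple | 2.50 | 79.1 | 15.4 |
| maple | 3.00 | 76.2 | 16.8 |
| birch | 0.250 | 96.8 | 3.4 |
| birch | 0.500 | 92.7 | 5.7 |
| birch | 1.33 | 83.6 | 13.0 |
| birch | 3.00 | 68.6 | 19.4 |

(standard deviation of a reading: 0.5 percentage points)

* part of the electrophile that has reacted at the end, violet
* part of the electrophile that has reacted at the end, green
* part of the electrophile that has reacted at the end, blue
* what raising the equivalents of nucleophile from its lowest to its highest value here does to the part of the electrophile that has reacted (changes below 5 percentage points count as none) (it falls / no change / it rises)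

- the earlier runs were read with a standard deviation of 0.5 percentage points
- candidate steps: electrophile + nucleophile -> acid set free + target; nucleophile + acid set free <-> protonated nucleophile; nucleophile + target -> over-reaction product; nucleophile + protic impurity -> quenched reagent

The half-life depends on the free nucleophile, so we keep a ledger of that reagent, using birch at its reading of 3.00 min. We debit the protic impurity at the start, assuming it is quenched early, and birch opens with 0.693 M free. Making target costs one nucleophile per electrophile lost, here 0.0659 M. We assume each acid set free takes a second nucleophile, the same amount again. Electrophile found neither as such nor as target we book as over-reaction product, 0.0252 M, at one nucleophile each. The books close at 0.536 M free, so the price is 2.38 nucleophile per electrophile lost. Violet's charge of 1.80 equiv lies below that price, so on this ledger nucleophile is the limiting reagent there.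

Taking the electrophile as pseudo-first-order at each moment, we define the half-life dose 3.39 M·min: the product of c(nucleophile) and time that one half-life of the electrophile takes. Ash, read the same way, gives 3.17 M·min, and we go on with birch's figure as an estimate.

Our reckoning for violet starts from 0.357 M free. Held there, that is 0.632 half-lives, or 35.5% reacted. Paying the price for this brings the close to 0.180 M, and the mean of opening and close gives 0.475 half-lives, so 28.0% has reacted. The same steps give 35.2% for green and 44.3% for blue.

The forecast says 29%, 36% and 44.5%, and it rises, reasoning that “Each electrophile consumed should also tie up a second nucleophile as its salt”. Our figures lie slightly lower.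

    electrophile + nucleophile → acid set free + target (k = 0.00340 /M/s)
    nucleophile + acid set free ⇌ protonated nucleophile, settled at all times (K = 23000 /M)
    nucleophile + target → over-reaction product (k = 0.00890 /M/s)
    nucleophile + protic impurity → quenched reagent (k = 0.0960 /M/s)

The flasks give 29.0%, 35.8% and 44.3%: it rises. Violet's free nucleophile, from 0.357 M to 0.213 M, makes 0.505 half-lives at our dose, leaving 70.5% against 71.0% found. Blue stands 15 percentage points above violet because of its larger charge of nucleophile: blue reaches 44.3%, and the same flask with 1.80 equiv reaches 29.0%. Blue carried on to 15 min has 0.791 further half-lives, taking the electrophile from 55.7% to 32.2%, and that flask holds 32.9%.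

(The readings were generated by integration on assumed constants, and the scatter is random.)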